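The synthesis rests on constructing benzene ring B around the chiral chain instead of attaching that chain to an arene. Ring B has oxygen on C7 and C8a, hydrogen on C5 and C8 and the stereogenic C3' on C6, which is the regiochemical signature of a vinylketene–ynol ether benzannulation. In one operation a chiral-pool α-diazo enone (C3' from methyl (S)-3-hydroxy-2-methylpropanoate, primary alcohol as silyl ether) and (triisopropylsilyloxy)ethyne give a phenol whose O7 is free and whose O8a is silylated, so the two oxygens are ready for methylation and pyran annulation. The C1'=C2' alkene is then made by Julia–Kocienski olefination with the ring A chromene aldehyde.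

Key step: step 6

Remark: C3' is never a reacting centre; its descriptor is S in the hydroxy ester and the aldehyde, R from the enone to the sulfone and S again in the target, only because CIP priorities change.

**Step 1**
Reactants: 1 methyl (S)-3-hydroxy-2-methylpropanoate
Product: 2 methyl (S)-3-(tert-butyldimethylsilyloxy)-2-methylpropanoate
Conditions: TBSCl, imidazole, CH2Cl2, 0 °C → rt
Reagents that add atoms: tert-butyldimethylsilyl chloride, CC(C)(C)[Si](C)(C)Cl
Why: Imidazole-promoted silylation of a primary alcohol (silyl ether protection) is routine and touches neither the ester nor the α-stereocentre.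

**Step 2**
Reactants: 2 methyl (S)-3-(tert-butyldimethylsilyloxy)-2-methylpropanoate
Product: 3 (S)-3-(tert-butyldimethylsilyloxy)-2-methylpropanal
Conditions: i-Bu2AlH (1.1 equiv), CH2Cl2, −78 °C; aq. potassium sodium tartrate
Reagents that add atoms: none
Why: At −78 °C the aluminium hemiacetal formed by a single hydride addition survives until the quench (partial ester reduction), so the aldehyde is released only on neutral work-up and is used crude to avoid α-epimerisation.

**Step 3**
Reactants: 3 (S)-3-(tert-butyldimethylsilyloxy)-2-methylpropanal; 4 1-(triphenylphosphoranylidene)propan-2-one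
Product: 5 (R,E)-6-(tert-butyldimethylsilyloxy)-5-methylhex-3-en-2-one
Conditions: CH2Cl2, rt → 40 °C
Reagents that add atoms: none
Why: The stabilised, essentially non-basic acetonyl ylide should give the (E)-enone (Wittig olefination) without enolising the α-branched aldehyde.

**Step 4**
Reactants: 5 (R,E)-6-(tert-butyldimethylsilyloxy)-5-methylhex-3-en-2-one
Product: 8 (R,E)-6-(tert-butyldimethylsilyloxy)-1-diazo-5-methylhex-3-en-2-one, via lithium enolate 6 (not isolated), via trifluoroacetyl diketone 7 (not isolated)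
Conditions: LiN(SiMe3)2, THF, −78 °C; CF3CO2CH2CF3; aq. HCl; then MsN3, Et3N, H2O, MeCN, rt
Reagents that add atoms: methanesulfonyl azide, CS(=O)(=O)N=[N+]=[N-] (the N2 unit); 2,2,2-trifluoroethyl trifluoroacetate, O=C(OCC(F)(F)F)C(F)(F)F, adds the trifluoroacetyl group only to intermediate 7
Why: Kinetic deprotonation occurs at the methyl group and not at the γ-hydrogen on C3', Claisen-type trifluoroacetylation activates that carbon, and the sulfonyl azide then transfers N2 with loss of the trifluoroacetyl group as the acylsulfonamide (detrifluoroacetylative diazo transfer, the standard entry to diazomethyl enones).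

**Step 5**
Reactants: 9 acetylene
Product: 12 (triisopropylsilyloxy)ethyne, via lithium acetylide 10 (not isolated), via lithium ethynolate 11 (not isolated)
Conditions: n-BuLi, THF, −78 °C (excess acetylene); t-BuOOLi (from t-BuOOH, LiN(SiMe3)2), −78 → −20 °C; TIPSOTf, −78 → 0 °C
Reagents that add atoms: tert-butyl hydroperoxide, CC(C)(C)OO (the oxygen atom); triisopropylsilyl trifluoromethanesulfonate, CC(C)[Si](C(C)C)(C(C)C)OS(=O)(=O)C(F)(F)F
Why: A lithium acetylide attacks the peroxide oxygen of t-BuOOLi to give the ynolate (acetylide oxygenation), which the hard, bulky silyl triflate should capture on oxygen to give the silyl ynol ether, while excess acetylene and low temperature hold back dilithium acetylide formation.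

**Step 6**
Reactants: 8 (R,E)-6-(tert-butyldimethylsilyloxy)-1-diazo-5-methylhex-3-en-2-one; 12 (triisopropylsilyloxy)ethyne
Product: 17 (R)-2-[1-(tert-butyldimethylsilyloxy)propan-2-yl]-5-(triisopropylsilyloxy)phenol, via vinylketene 13 (not isolated), via vinylcyclobutenone 14 (not isolated), via dienylketene 15 (not isolated), via cyclohexadienone 16 (not isolated)
Conditions: hν (254 nm, quartz), ClCH2CH2Cl, rt; then 80 °C
Reagents that add atoms: none
Why: Photolysis expels N2 and Wolff rearrangement (1,2-shift of the alkenyl carbon, bond C4a–C5) gives vinylketene 13, which the electron-rich ynol ether 12 traps at room temperature in a [2+2] cycloaddition (bonds C7–C8 and C4a–C8a) to give vinylcyclobutenone 14. On warming, 14 opens by 4π-electrocyclic cleavage to dienylketene 15, which closes ring B by thermal disrotatory 6π-electrocyclisation (bond C6–C7) to dienone 16 and tautomerises to phenol 17. This is the photochemical Wolff variant of the Danheiser benzannulation, a known reaction of α-diazo enones with siloxyalkynes. No stereocentre is created, since the sp3 ring carbons of 14 and 16 vanish on aromatisation and C3' lies outside every reacting π-system. The one selectivity required is the orientation of the [2+2] step, and it is fixed by polarity: the nucleophilic CH terminus of the ynol ether bonds to the electrophilic ketene carbon, which puts OH on C7, the silyloxy group on C8a and H on C8. The (E)-alkene holds the C3' hydrogen away from the ketene, so a 1,5-hydrogen shift cannot compete.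

**Step 7**
Reactants: 17 (R)-2-[1-(tert-butyldimethylsilyloxy)propan-2-yl]-5-(triisopropylsilyloxy)phenol
Product: 18 (R)-tert-butyl{2-[2-methoxy-4-(triisopropylsilyloxy)phenyl]propoxy}dimethylsilane
Conditions: MeI, K2CO3, acetone, 50 °C
Reagents that add atoms: iodomethane, CI
Why: Williamson methylation of the only free phenol should be clean because the aryl TIPS ether and the alkyl TBS ether tolerate K2CO3 in dry acetone, so O7 alone is methylated.

**Step 8**
Reactants: 18 (R)-tert-butyl{2-[2-methoxy-4-(triisopropylsilyloxy)phenyl]propoxy}dimethylsilane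
Product: 19 (R)-4-(1-hydroxypropan-2-yl)-3-methoxyphenol
Conditions: Bu4NF, THF, 0 °C → rt; aq. NH4Cl
Reagents that add atoms: none
Why: Fluoride cleaves the aryl and the alkyl silyl ether in one operation (desilylation), unmasking O8a and the primary alcohol.

**Step 9**
Reactants: 19 (R)-4-(1-hydroxypropan-2-yl)-3-methoxyphenol; 20 3-chloro-3-methylbut-1-yne
Product: 21 (R)-2-{2-methoxy-4-[(2-methylbut-3-yn-2-yl)oxy]phenyl}propan-1-ol
Conditions: DBU, CuCl2·2H2O (cat.), MeCN, 0 °C → rt
Reagents that add atoms: none
Why: DBU ionises only the phenol, and the copper-catalysed substitution of the tertiary propargylic chloride (through a copper allenylidene) then gives the aryl 1,1-dimethylpropargyl ether and leaves the aliphatic alcohol untouched (chemoselective O-propargylation).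

**Step 10**
Reactants: 21 (R)-2-{2-methoxy-4-[(2-methylbut-3-yn-2-yl)oxy]phenyl}propan-1-ol
Product: 24 (R)-2-(7-methoxy-2,2-dimethyl-2H-chromen-6-yl)propan-1-ol, via allenylphenol 22 (not isolated), via quinone methide 23 (not isolated)
Conditions: o-xylene, 140 °C
Reagents that add atoms: none
Why: Aromatic propargyl Claisen rearrangement to the less hindered ortho carbon C4a (C8 is flanked by both oxygens) gives allenylphenol 22, whose 1,5-hydrogen shift to quinone methide 23 and oxa-6π-electrocyclisation close the 2,2-dimethylpyran.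

**Step 11**
Reactants: 24 (R)-2-(7-methoxy-2,2-dimethyl-2H-chromen-6-yl)propan-1-ol
Product: 25 5-{[(2R)-2-(7-methoxy-2,2-dimethyl-2H-chromen-6-yl)propyl]sulfanyl}-1-phenyl-1H-tetrazole
Conditions: 1-phenyl-1H-tetrazole-5-thiol, PPh3, DIAD, THF, 0 °C → rt
Reagents that add atoms: 1-phenyl-1H-tetrazole-5-thiol, Sc1nnnn1-c1ccccc1
Why: Mitsunobu thioetherification of the primary alcohol with the acidic tetrazolethiol takes place at CH2 and does not involve the neighbouring stereocentre.

**Step 12**
Reactants: 25 5-{[(2R)-2-(7-methoxy-2,2-dimethyl-2H-chromen-6-yl)propyl]sulfanyl}-1-phenyl-1H-tetrazole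
Product: 26 5-{[(2R)-2-(7-methoxy-2,2-dimethyl-2H-chromen-6-yl)propyl]sulfonyl}-1-phenyl-1H-tetrazole
Conditions: (NH4)6Mo7O24·4H2O (cat.), 30% H2O2, EtOH, 0 °C → rt
Reagents that add atoms: hydrogen peroxide, OO
Why: Peroxomolybdate-catalysed oxidation with H2O2 (sulfide to sulfone) is selective for sulfur and should spare the chromene double bond, which a peracid would epoxidise.

**Step 13**
Reactants: 27 4-hydroxy-2-methoxybenzaldehyde; 20 3-chloro-3-methylbut-1-yne
Product: 28 2-methoxy-4-[(2-methylbut-3-yn-2-yl)oxy]benzaldehyde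
Conditions: DBU, CuCl2·2H2O (cat.), MeCN, 0 °C → rt
Reagents that add atoms: none
Why: The copper-catalysed propargylation (O-propargylation of a phenoxide) works particularly well for electron-poor phenols such as a para-hydroxybenzaldehyde.

**Step 14**
Reactants: 28 2-methoxy-4-[(2-methylbut-3-yn-2-yl)oxy]benzaldehyde
Product: 31 7-methoxy-2,2-dimethyl-2H-chromene-6-carbaldehyde, via formyl allenylphenol 29 (not isolated), via formyl quinone methide 30 (not isolated)
Conditions: PhNEt2, 190 °C
Reagents that add atoms: none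
Why: Propargyl Claisen rearrangement to C5 of the benzaldehyde (C3 between the two oxygens is more hindered), then 1,5-hydrogen shift and oxa-6π-electrocyclisation through 29 and 30, should give the linear 6-formyl-7-methoxychromene.

**Step 15**
Reactants: 26 5-{[(2R)-2-(7-methoxy-2,2-dimethyl-2H-chromen-6-yl)propyl]sulfonyl}-1-phenyl-1H-tetrazole; 31 7-methoxy-2,2-dimethyl-2H-chromene-6-carbaldehyde
Product: 33 6,6'-[(1E,3S)-but-1-ene-1,3-diyl]bis(7-methoxy-2,2-dimethyl-2H-chromene), via potassium sulfonyl carbanion 32 (not isolated)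
Conditions: KN(SiMe3)2, DME, −60 °C; then 31, −60 °C → rt
Reagents that add atoms: none
Why: In this Julia–Kocienski olefination the metalated tetrazolyl sulfone adds to the aromatic aldehyde and Smiles rearrangement with anti-elimination of SO2 and the tetrazolone gives the alkene, (E)-selectively for 1-phenyltetrazolyl sulfones with a potassium counter-ion in DME, while the base is too weak to remove the benzylic C3' hydrogen, so the stereocentre is retained.

**Compound list**
1 | methyl (S)-3-hydroxy-2-methylpropanoate | COC(=O)[C@@H](C)CO | starting material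
2 | methyl (S)-3-(tert-butyldimethylsilyloxy)-2-methylpropanoate | COC(=O)[C@@H](C)CO[Si](C)(C)C(C)(C)C | intermediate
3 | (S)-3-(tert-butyldimethylsilyloxy)-2-methylpropanal | O=C[C@@H](C)CO[Si](C)(C)C(C)(C)C | intermediate
4 | 1-(triphenylphosphoranylidene)propan-2-one | CC(=O)C=P(c1ccccc1)(c1ccccc1)c1ccccc1 | starting material
5 | (R,E)-6-(tert-butyldimethylsilyloxy)-5-methylhex-3-en-2-one | CC(=O)/C=C/[C@@H](C)CO[Si](C)(C)C(C)(C)C | intermediate
6 | lithium (R,E)-6-(tert-butyldimethylsilyloxy)-5-methylhexa-1,3-dien-2-olate | [Li+].[O-]C(=C)/C=C/[C@@H](C)CO[Si](C)(C)C(C)(C)C | intermediate (not isolated)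
7 | (5E,7R)-8-(tert-butyldimethylsilyloxy)-1,1,1-trifluoro-7-methyloct-5-ene-2,4-dione | O=C(CC(=O)C(F)(F)F)/C=C/[C@@H](C)CO[Si](C)(C)C(C)(C)C | intermediate (not isolated)
8 | (R,E)-6-(tert-butyldimethylsilyloxy)-1-diazo-5-methylhex-3-en-2-one | O=C(C=[N+]=[N-])/C=C/[C@@H](C)CO[Si](C)(C)C(C)(C)C | intermediate
9 | acetylene | C#C | starting material
10 | lithium acetylide | [Li+].[C-]#C | intermediate (not isolated)
11 | lithium ethynolate | [Li+].[O-]C#C | intermediate (not isolated)
12 | (triisopropylsilyloxy)ethyne | C#CO[Si](C(C)C)(C(C)C)C(C)C | intermediate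
13 | (3E,5R)-6-(tert-butyldimethylsilyloxy)-5-methylhexa-1,3-dien-1-one | O=C=C/C=C/[C@@H](C)CO[Si](C)(C)C(C)(C)C | intermediate (not isolated)
14 | 4-[(1E,3R)-4-(tert-butyldimethylsilyloxy)-3-methylbut-1-en-1-yl]-3-(triisopropylsilyloxy)cyclobut-2-en-1-one (both C4 epimers) | O=C1C=C(O[Si](C(C)C)(C(C)C)C(C)C)C1/C=C/[C@@H](C)CO[Si](C)(C)C(C)(C)C | intermediate (not isolated)
15 | (3E,5E,7R)-8-(tert-butyldimethylsilyloxy)-7-methyl-3-(triisopropylsilyloxy)octa-1,3,5-trien-1-one | O=C=C/C(O[Si](C(C)C)(C(C)C)C(C)C)=C\C=C\[C@@H](C)CO[Si](C)(C)C(C)(C)C | intermediate (not isolated)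
16 | 6-[(R)-1-(tert-butyldimethylsilyloxy)propan-2-yl]-3-(triisopropylsilyloxy)cyclohexa-2,4-dien-1-one (both C6 epimers) | O=C1C=C(O[Si](C(C)C)(C(C)C)C(C)C)C=CC1[C@@H](C)CO[Si](C)(C)C(C)(C)C | intermediate (not isolated)
17 | (R)-2-[1-(tert-butyldimethylsilyloxy)propan-2-yl]-5-(triisopropylsilyloxy)phenol | Oc1cc(O[Si](C(C)C)(C(C)C)C(C)C)ccc1[C@@H](C)CO[Si](C)(C)C(C)(C)C | intermediate
18 | (R)-tert-butyl{2-[2-methoxy-4-(triisopropylsilyloxy)phenyl]propoxy}dimethylsilane | COc1cc(O[Si](C(C)C)(C(C)C)C(C)C)ccc1[C@@H](C)CO[Si](C)(C)C(C)(C)C | intermediate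
19 | (R)-4-(1-hydroxypropan-2-yl)-3-methoxyphenol | COc1cc(O)ccc1[C@@H](C)CO | intermediate
20 | 3-chloro-3-methylbut-1-yne | C#CC(C)(C)Cl | starting material
21 | (R)-2-{2-methoxy-4-[(2-methylbut-3-yn-2-yl)oxy]phenyl}propan-1-ol | COc1cc(OC(C)(C)C#C)ccc1[C@@H](C)CO | intermediate
22 | 4-[(R)-1-hydroxypropan-2-yl]-5-methoxy-2-(3-methylbuta-1,2-dien-1-yl)phenol | COc1cc(O)c(C=C=C(C)C)cc1[C@@H](C)CO | intermediate (not isolated)
23 | (6Z)-4-[(R)-1-hydroxypropan-2-yl]-3-methoxy-6-(3-methylbut-2-en-1-ylidene)cyclohexa-2,4-dien-1-one | O=C1C=C(OC)C([C@@H](C)CO)=C/C1=C/C=C(C)C | intermediate (not isolated)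
24 | (R)-2-(7-methoxy-2,2-dimethyl-2H-chromen-6-yl)propan-1-ol | COc1cc2c(cc1[C@@H](C)CO)C=CC(C)(C)O2 | intermediate
25 | 5-{[(2R)-2-(7-methoxy-2,2-dimethyl-2H-chromen-6-yl)propyl]sulfanyl}-1-phenyl-1H-tetrazole | COc1cc2c(cc1[C@@H](C)CSc1nnnn1-c1ccccc1)C=CC(C)(C)O2 | intermediate
26 | 5-{[(2R)-2-(7-methoxy-2,2-dimethyl-2H-chromen-6-yl)propyl]sulfonyl}-1-phenyl-1H-tetrazole | COc1cc2c(cc1[C@@H](C)CS(=O)(=O)c1nnnn1-c1ccccc1)C=CC(C)(C)O2 | intermediate
27 | 4-hydroxy-2-methoxybenzaldehyde | COc1cc(O)ccc1C=O | starting material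
28 | 2-methoxy-4-[(2-methylbut-3-yn-2-yl)oxy]benzaldehyde | COc1cc(OC(C)(C)C#C)ccc1C=O | intermediate
29 | 4-hydroxy-2-methoxy-5-(3-methylbuta-1,2-dien-1-yl)benzaldehyde | COc1cc(O)c(C=C=C(C)C)cc1C=O | intermediate (not isolated)
30 | (6Z)-4-formyl-3-methoxy-6-(3-methylbut-2-en-1-ylidene)cyclohexa-2,4-dien-1-one | O=C1C=C(OC)C(C=O)=C/C1=C/C=C(C)C | intermediate (not isolated)
31 | 7-methoxy-2,2-dimethyl-2H-chromene-6-carbaldehyde | COc1cc2c(cc1C=O)C=CC(C)(C)O2 | intermediate
32 | potassium salt of the α-sulfonyl carbanion of 26 | [K+].COc1cc2c(cc1[C@@H](C)[CH-]S(=O)(=O)c1nnnn1-c1ccccc1)C=CC(C)(C)O2 | intermediate (not isolated)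
33 | 6,6'-[(1E,3S)-but-1-ene-1,3-diyl]bis(7-methoxy-2,2-dimethyl-2H-chromene) | COc1cc2c(cc1/C=C/[C@H](C)c1cc3c(cc1OC)OC(C)(C)C=C3)C=CC(C)(C)O2 | target

**Step count and risks**
Total step count: 15. Longest linear sequence: 12 steps (steps 1–4, 6–12 and 15, from compound 1).

**Step 6 (benzannulation).** The vinylketene may be consumed before it meets the ynol ether, by dimerisation, by acylating the product phenol, or after photoisomerisation of the enone by a 1,5-hydrogen shift. The photolysis may also stall as the products absorb the light. The fallback gives up the ring construction and installs C3' on the preformed chromene by auxiliary-controlled alkylation. It sets out from aldehyde 31 and returns to the route at alcohol 24, which continues with step 11. Reductive cyanation of 31 with TosMIC (t-BuOK, DME, then MeOH at reflux; van Leusen reaction) should give 2-(7-methoxy-2,2-dimethyl-2H-chromen-6-yl)acetonitrile F1. Hydrolysis (KOH, aqueous EtOH, reflux) gives 2-(7-methoxy-2,2-dimethyl-2H-chromen-6-yl)acetic acid F2. Its mixed pivalic anhydride (PivCl, Et3N, THF) acylates lithiated (R)-4-benzyloxazolidin-2-one to give (R)-4-benzyl-3-[2-(7-methoxy-2,2-dimethyl-2H-chromen-6-yl)acetyl]oxazolidin-2-one F3. NaN(SiMe3)2 (THF, −78 °C) and then MeI should methylate the chelated (Z)-enolate on the face away from the benzyl group (Evans alkylation) to give (R)-4-benzyl-3-[(R)-2-(7-methoxy-2,2-dimethyl-2H-chromen-6-yl)propanoyl]oxazolidin-2-one F4. LiBH4 (THF, MeOH) then reduces off the auxiliary and delivers 24.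

**Step 5 (silyl ynol ether).** The monolithium acetylide may disproportionate, the oxygen transfer may remain incomplete, and the unsubstituted ynolate may be silylated on carbon (to the silylketene) instead of on oxygen. The fallback replaces the silyl ynol ether by an alkyl ynol ether made without any ynolate. It sets out from diazo enone 8 and returns to the route at diol 19. 2-Propanol (KH, THF) adds to trichloroethylene by way of dichloroacetylene to give (E)-1,2-dichloro-1-(propan-2-yloxy)ethene F5. n-BuLi (2 equiv, −78 °C; elimination, then chlorine–lithium exchange) followed by MeOH gives 2-(ethynyloxy)propane F6. Irradiation of 8 with F6 under the conditions of step 6 (alkoxyalkynes are established partners in this benzannulation) should give (R)-2-[1-(tert-butyldimethylsilyloxy)propan-2-yl]-5-(propan-2-yloxy)phenol F7. Methylation as in step 7 gives (R)-tert-butyl{2-[2-methoxy-4-(propan-2-yloxy)phenyl]propoxy}dimethylsilane F8. BCl3 (CH2Cl2, −78 → 0 °C, aqueous work-up) should cleave the isopropyl aryl ether selectively beside the methyl ether and also remove the TBS group, giving 19.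

**Step 15 (olefination).** The addition–elimination sequence may lose (E)-selectivity, or the metalated sulfone may be consumed by attacking the tetrazole of a second sulfone molecule. The fallback is a Julia–Lythgoe olefination, in which the alkene geometry is set in a reductive elimination that favours the (E)-isomer. It sets out from alcohol 24 and returns to the route at target 33. PhSSPh and Bu3P (THF) convert 24 into (R)-7-methoxy-2,2-dimethyl-6-[1-(phenylsulfanyl)propan-2-yl]-2H-chromene F9. Oxidation as in step 12 gives (R)-7-methoxy-2,2-dimethyl-6-[1-(phenylsulfonyl)propan-2-yl]-2H-chromene F10. n-BuLi (THF, −78 °C), then aldehyde 31, then Ac2O should give (3R)-1,3-bis(7-methoxy-2,2-dimethyl-2H-chromen-6-yl)-2-(phenylsulfonyl)butyl acetate F11 as a mixture of diastereomers at C1 and C2. SmI2 (THF, DMPU) then eliminates acetate and sulfinate to give 33.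

**Further compounds**
F1 | step 6 | 2-(7-methoxy-2,2-dimethyl-2H-chromen-6-yl)acetonitrile | COc1cc2c(cc1CC#N)C=CC(C)(C)O2
F2 | step 6 | 2-(7-methoxy-2,2-dimethyl-2H-chromen-6-yl)acetic acid | COc1cc2c(cc1CC(=O)O)C=CC(C)(C)O2
F3 | step 6 | (R)-4-benzyl-3-[2-(7-methoxy-2,2-dimethyl-2H-chromen-6-yl)acetyl]oxazolidin-2-one | COc1cc2c(cc1CC(=O)N1C(=O)OC[C@H]1Cc1ccccc1)C=CC(C)(C)O2
F4 | step 6 | (R)-4-benzyl-3-[(R)-2-(7-methoxy-2,2-dimethyl-2H-chromen-6-yl)propanoyl]oxazolidin-2-one | COc1cc2c(cc1[C@@H](C)C(=O)N1C(=O)OC[C@H]1Cc1ccccc1)C=CC(C)(C)O2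
F5 | step 5 | (E)-1,2-dichloro-1-(propan-2-yloxy)ethene | Cl/C(OC(C)C)=C/Cl
F6 | step 5 | 2-(ethynyloxy)propane | C#COC(C)C
F7 | step 5 | (R)-2-[1-(tert-butyldimethylsilyloxy)propan-2-yl]-5-(propan-2-yloxy)phenol | Oc1cc(OC(C)C)ccc1[C@@H](C)CO[Si](C)(C)C(C)(C)C
F8 | step 5 | (R)-tert-butyl{2-[2-methoxy-4-(propan-2-yloxy)phenyl]propoxy}dimethylsilane | COc1cc(OC(C)C)ccc1[C@@H](C)CO[Si](C)(C)C(C)(C)C
F9 | step 15 | (R)-7-methoxy-2,2-dimethyl-6-[1-(phenylsulfanyl)propan-2-yl]-2H-chromene | COc1cc2c(cc1[C@@H](C)CSc1ccccc1)C=CC(C)(C)O2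
F10 | step 15 | (R)-7-methoxy-2,2-dimethyl-6-[1-(phenylsulfonyl)propan-2-yl]-2H-chromene | COc1cc2c(cc1[C@@H](C)CS(=O)(=O)c1ccccc1)C=CC(C)(C)O2
F11 | step 15 | (3R)-1,3-bis(7-methoxy-2,2-dimethyl-2H-chromen-6-yl)-2-(phenylsulfonyl)butyl acetate (diastereomers at C1 and C2) | CC(=O)OC(c1cc2c(cc1OC)OC(C)(C)C=C2)C([C@H](C)c1cc2c(cc1OC)OC(C)(C)C=C2)S(=O)(=O)c1ccccc1
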